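I decided to carry one number through the four flasks: the span, the rise in temperature that buys a power of ten in the making of target.

| setting | delta | alpha | eta | autumn | dusk | winter | dawn |
|---|---|---|---|---|---|---|---|
| substrate | 0.29 M | 0.29 M | 0.43 M | 0.29 M | 0.29 M | 0.29 M | 0.29 M |
| reagent | 1 equiv | 2.2 equiv | 1.5 equiv | 1.50 equiv | 1.50 equiv | 1.50 equiv | 1.50 equiv |
| temperature | 65 °C | 85 °C | 65 °C |  | 70 °C | 85 °C | 100 °C |
| remark | run made earlier | run made earlier | run made earlier | at 70 °C until 80 s, from then on at 100 °C |  |  |  |
| time |  |  |  | 6.0 min | 6.0 min | 6.0 min | 6.0 min |

delta run (percent of the substrate charged)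

| time / min | target / % |
|---|---|
| 0.833 | 0.4 |
| 2.00 | 1.3 |
| 2.50 | 1.1 |
| 4.00 | 3.6 |

alpha run (percent of the substrate charged)

| time / s | target / % |
|---|---|
| 12.0 | 1.0 |
| 40.0 | 9.1 |
| 80.0 | 19.0 |
| 120 | 27.4 |

eta run (percent of the substrate charged)

| time / min | target / % |
|---|---|
| 0.833 | 0.5 |
| 2.00 | 2.4 |
| 2.50 | 3.6 |
| 4.00 | 6.5 |

(readings scatter by 0.3 percentage points)

- which flask leads in amount of target, in percent of the substrate charged ("all alike" within 1.5 percentage points) (autumn / dusk / winter / dawn / all alike)
- how much target is there at the end, in percent of the substrate charged: autumn
- how much target is there at the end, in percent of the substrate charged: dusk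
- how much target is there at the end, in percent of the substrate charged: winter
- how much target is there at the end, in percent of the substrate charged: dawn

- in percentages every species weighs as the substrate in it: one homo dimer counts as two
- for target the crystals are counted in
- as a solid, counted per litre of solution: crystals
- on the list of suspects stand: substrate <-> tautomer; substrate + reagent -> isomer of the product; reagent + tautomer -> target; 2 substrate -> homo dimer; crystals <-> target

The list of suspects has substrate turning reversibly into tautomer, tautomer meeting reagent to give target, and two ways of losing substrate: with reagent to the isomer of the product, or with itself to the homo dimer. The readings were of target.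

The eta and alpha runs held nearly the same reagent, 0.645 M and 0.638 M. Their readings at the same time, 2.4% and 27.4%, differ by a factor of 11.4 over 20.0 K. That gave the span 18.9 K.

But those two runs differ in substrate too. So I looked at delta and eta, but they differ in substrate as well as in reagent: reagent rose by a factor of 2.22 and the last reading of target, in percent of each run's own charge, by 1.81. That pair could not part the two settings, so the doubt stayed on the span.

For winter I took the last stretch of alpha, scaled it to winter's reagent and ran it straight for the whole time, which gave 51.5%. Alpha's last stretch rose by 8.4 percentage points against 9.9 points for the equal stretch before it, so I expected winter somewhat lower. The span took dusk down to 8.32%. It took dawn up to 319%, which is absurd, since the charge holds 100%. So the span could not give dawn's end, and alpha's last reading, 27.4%, was still above the one before it. For autumn it counted the cold 80 s as 2.08 s at the hot temperature, which gave autumn 4.70 min of hot time against dawn's 6.0 min. That sum counted the making of target and left out any loss of substrate during the cold stage.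

The forecast named dawn, with 12% for dusk (9% to 16%), 44% for winter (36% to 51%), 75% for autumn (55% to 87%) and 79% for dawn (58% to 91%): “Dawn leads narrowly over autumn”. Its dusk stood above my 8.32%.

The flasks gave 15.6% in dusk, 39.5% in winter, 43.1% in autumn and 51.5% in dawn, so dawn led.

    substrate ⇌ tautomer (K = 2.90, k = 0.120 min⁻¹, Ea = 109 kJ mol⁻¹, ΔH = −18.0 kJ mol⁻¹)
    substrate + reagent → isomer of the product (k = 0.240 M⁻¹ min⁻¹, Ea = 57.0 kJ mol⁻¹)
    reagent + tautomer → target (k = 0.710 M⁻¹ min⁻¹, Ea = 77.0 kJ mol⁻¹)
    2 substrate → homo dimer (k = 0.530 M⁻¹ min⁻¹, Ea = 78.0 kJ mol⁻¹)
    crystals ⇌ target, rate k5*(cs5 - [target]) while solid is left; crystals form when [target] > cs5 (solubility = 0.230 M, k = 20.0 min⁻¹)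
    (constants at 70 °C)

Dawn stopped short through the homo dimer, the main reason: the same flask without that step gives 77.7% of target against 51.5%. At its change of temperature, at 1.33 min, autumn held 2.18% of target beside 23.2% of homo dimer, though the span had valued that cold stage at 2.08 s of hot time, and it ended 8.4 points behind dawn. Dusk left until 60.0 min counts by the span as 1.56 min at dawn's temperature, and dusk then held 32.8% of target.

The runs were generated by integration with made-up constants; scatter was added.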